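The strategy rests on cutting ring A of the target. Ring A is the 6-methyl-2-pyranone made of C1, O2, C3, C4, C4a and C8a. It is cut into three simple pieces: an acetyl unit (C3 and its methyl), a terminal alkyne (C4–C4a) and a malonate (C8a, C1 and the future C8). One pot joins them. Acylation of the alkyne, conjugate addition of the malonate and lactonisation form C3–C4, C4a–C8a and O2–C1. An ester remains on C8a for a closing Dieckmann reaction that makes ring B. The alkyne partner is an enantiopure α-quaternary alkynyl ethyl ketone that already holds C5 with its methyl and farnesyl groups. Its stereocentre comes from enzymatic desymmetrisation of a prochiral malonate.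

Key step: step 8

Assumption: pig liver esterase is taken to hydrolyse the pro-S ester of 3, the sense known for 2-alkyl-2-methylmalonates with long lipophilic chains, which gives (R)-4.

Notation: farnesyl means (2E,6E)-3,7,11-trimethyldodeca-2,6,10-trien-1-yl, and atom labels C1–C8a follow isochromene numbering of the target. The spatial arrangement at the quaternary carbon is fixed in step 2 and never changes. Compound 4 is R and all later compounds are S only because the priorities of the two arms are exchanged.

Step 1
Reactants: 1 dimethyl methylmalonate; 2 (2E,6E)-farnesyl bromide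
Product: 3 dimethyl 2-[(2E,6E)-farnesyl]-2-methylmalonate
Conditions: NaH (1.1 equiv), THF/DMF, 0 °C; then 2, 0 °C to rt
Reagents that add atoms: none
Why: Malonate alkylation by SN2: the soft sodium enolate of 1 should displace the primary allylic bromide of 2 at its CH2 terminus without allylic transposition or loss of alkene geometry, and the fully substituted product cannot be alkylated twice.

Step 2
Reactants: 3 dimethyl 2-[(2E,6E)-farnesyl]-2-methylmalonate
Product: 4 (2R,4E,8E)-2-(methoxycarbonyl)-2,5,9,13-tetramethyltetradeca-4,8,12-trienoic acid (the R half-ester)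
Conditions: pig liver esterase, 0.1 M phosphate buffer pH 7.5, DMSO (20 vol%), pH-stat with 1 M NaOH, 25 °C; then 1 M HCl to pH 3
Reagents that add atoms: water, O
Why: Enzymatic desymmetrisation of a prochiral diester: the hydrolase places the long lipophilic chain in its large hydrophobic pocket and should cleave only the pro-S ester, which sets the quaternary stereocentre (later C5) as R, while the resulting carboxylate is no longer a substrate, so that hydrolysis stops at the half-ester.

Step 3
Reactants: 4 the R half-ester
Product: 5 (2S,4E,8E)-2-(hydroxymethyl)-2,5,9,13-tetramethyltetradeca-4,8,12-trienoic acid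
Conditions: LiOMe (1.0 equiv), THF, 0 °C; then LiBH4 (2.5 equiv), THF, 0 to 45 °C; 1 M HCl to pH 3, 0 °C
Reagents that add atoms: none
Why: Chemoselective borohydride reduction: the preformed lithium carboxylate is inert to LiBH4 and liberates no borane that could hydroborate the trisubstituted alkenes, so that only the methyl ester is reduced, and the descriptor changes from R to S through a change of priorities alone.

Step 4
Reactants: 5 the hydroxy acid
Product: 6 (2S,4E,8E)-2-(hydroxymethyl)-N-methoxy-N,2,5,9,13-pentamethyltetradeca-4,8,12-trienamide
Conditions: MeNH(OMe)·HCl, EDC·HCl, HOBt, N-methylmorpholine, CH2Cl2, 0 °C to rt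
Reagents that add atoms: N,O-dimethylhydroxylamine hydrochloride, CNOC.Cl
Why: Carbodiimide/HOBt amide coupling: the amine should outcompete the neopentyl hydroxyl group for the active ester, and the Weinreb amide stores the acid arm as a latent ethyl ketone that withstands the oxidation and homologation to come.

Step 5
Reactants: 6 the hydroxy Weinreb amide
Product: 7 (2S,4E,8E)-2-formyl-N-methoxy-N,2,5,9,13-pentamethyltetradeca-4,8,12-trienamide
Conditions: Dess–Martin periodinane, CH2Cl2, 0 °C to rt
Reagents that add atoms: none
Why: Dess–Martin oxidation: the neutral to weakly acidic conditions should convert the neopentyl alcohol into the aldehyde without touching the three alkenes or the amide, and the α-carbon bears no hydrogen that could be lost.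

Step 6
Reactants: 7 the formyl Weinreb amide
Product: 8 (2S,4E,8E)-2-ethynyl-N-methoxy-N,2,5,9,13-pentamethyltetradeca-4,8,12-trienamide
Conditions: dimethyl (1-diazo-2-oxopropyl)phosphonate, K2CO3, MeOH, 0 °C to rt
Reagents that add atoms: dimethyl (1-diazo-2-oxopropyl)phosphonate, CC(=O)C(=[N+]=[N-])P(=O)(OC)OC
Why: Ohira–Bestmann variant of the Seyferth–Gilbert homologation: methanolysis unmasks the diazomethylphosphonate anion, which olefinates the aldehyde, and loss of N2 with a 1,2-hydrogen shift gives the terminal alkyne, while deformylation should stay slow because an amide enolate is a poor leaving group.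

Step 7
Reactants: 8 the alkynyl Weinreb amide
Product: 9 (4S)-4-[(2E,6E)-farnesyl]-4-methylhex-5-yn-3-one
Conditions: EtMgBr (3 equiv), THF, 0 °C (8 added to the Grignard reagent), then rt; 1 M HCl, 0 °C
Reagents that add atoms: ethylmagnesium bromide, CC[Mg]Br
Why: Weinreb ketone synthesis: one equivalent of EtMgBr is spent on the alkyne C–H, a second adds to the amide to give a chelated tetrahedral adduct that collapses to the ketone only on work-up, and placing this step after the homologation avoids a base-labile 2,2-disubstituted β-keto aldehyde.

Step 8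
Reactants: 9 (4S)-4-[(2E,6E)-farnesyl]-4-methylhex-5-yn-3-one; 10 acetyl chloride; 11 dimethyl malonate
Product: 14 methyl 4-[(1S)-1-[(2E,6E)-farnesyl]-1-methyl-2-oxobutyl]-6-methyl-2-oxo-2H-pyran-3-carboxylate, via ynone 12 (not isolated), via Michael adduct 13 (not isolated)
Conditions: PdCl2(PPh3)2 (2 mol%), CuI (4 mol%), Et3N (1.05 equiv), 10 (1.2 equiv, added last), THF, rt; then 11 (1.5 equiv), DBU (2.0 equiv), 60 °C
Reagents that add atoms: none
Why: Oxidative addition of 10 to zerovalent palladium (formed in the flask from PdCl2(PPh3)2), transmetallation with the copper acetylide of 9 and reductive elimination forge C3–C4 and give ynone 12, the single equivalent of Et3N keeping ketene formation from 10 low. DBU then generates the malonate anion, which adds in Michael fashion to the ynone β-carbon C4a (bond C4a–C8a), and the delocalised anion of 13 equilibrates its C4a=C4 geometry until the oxygen of the former acetyl carbonyl lies cis to an ester. The O2–C1 closure is a 6-exo-trig acyl substitution that expels methoxide and is driven by formation of the conjugated 2-pyranone ring A. The sequence is the known consecutive acyl Sonogashira coupling, Michael addition and cyclocondensation of acid chlorides, terminal alkynes and malonates, applied here to a tertiary propargylic alkyne. No stereocentre is created: C5 bears no hydrogen, so it cannot epimerise and 12 cannot isomerise to an allenone, and the rod-shaped alkyne keeps C4a accessible beside the quaternary carbon. Regiochemistry is inherent (acylation at the terminal C–H, attack of the soft carbanion at the β-carbon rather than at either ketone), and the C6 ketone stays a spectator because DBU hardly enolises it, any early Dieckmann closure merely advancing material to 15.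

Step 9
Reactants: 14 the pyranone ester
Product: 15 (5S)-5-[(2E,6E)-farnesyl]-8-hydroxy-3,5,7-trimethyl-1H-isochromene-1,6(5H)-dione (target)
Conditions: LiN(SiMe3)2 (3.0 equiv), THF, −78 to 0 °C; then 1 M HCl, 0 °C
Reagents that add atoms: none
Why: Dieckmann condensation (6-exo-trig acyl substitution): the ketone can enolise only towards C7 because C5 is quaternary, the enolate attacks the neighbouring C8 ester to close ring B, and irreversible deprotonation of the resulting β-dicarbonyl drives the reaction, acidification giving the C8 enol hydrogen-bonded to the C1 carbonyl with C5 untouched.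

Compound list
1 | dimethyl methylmalonate | COC(=O)C(C)C(=O)OC | starting material
2 | (2E,6E)-farnesyl bromide | CC(C)=CCC/C(C)=C/CC/C(C)=C/CBr | starting material
3 | dimethyl 2-[(2E,6E)-farnesyl]-2-methylmalonate | CC(C)=CCC/C(C)=C/CC/C(C)=C/CC(C)(C(=O)OC)C(=O)OC | intermediate
4 | (2R,4E,8E)-2-(methoxycarbonyl)-2,5,9,13-tetramethyltetradeca-4,8,12-trienoic acid | CC(C)=CCC/C(C)=C/CC/C(C)=C/C[C@](C(=O)OC)(C)C(=O)O | intermediate
5 | (2S,4E,8E)-2-(hydroxymethyl)-2,5,9,13-tetramethyltetradeca-4,8,12-trienoic acid | CC(C)=CCC/C(C)=C/CC/C(C)=C/C[C@](CO)(C)C(=O)O | intermediate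
6 | (2S,4E,8E)-2-(hydroxymethyl)-N-methoxy-N,2,5,9,13-pentamethyltetradeca-4,8,12-trienamide | CC(C)=CCC/C(C)=C/CC/C(C)=C/C[C@](CO)(C)C(=O)N(C)OC | intermediate
7 | (2S,4E,8E)-2-formyl-N-methoxy-N,2,5,9,13-pentamethyltetradeca-4,8,12-trienamide | CC(C)=CCC/C(C)=C/CC/C(C)=C/C[C@](C=O)(C)C(=O)N(C)OC | intermediate
8 | (2S,4E,8E)-2-ethynyl-N-methoxy-N,2,5,9,13-pentamethyltetradeca-4,8,12-trienamide | CC(C)=CCC/C(C)=C/CC/C(C)=C/C[C@](C#C)(C)C(=O)N(C)OC | intermediate
9 | (4S)-4-[(2E,6E)-farnesyl]-4-methylhex-5-yn-3-one | CC(C)=CCC/C(C)=C/CC/C(C)=C/C[C@](C#C)(C)C(=O)CC | intermediate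
10 | acetyl chloride | CC(=O)Cl | starting material
11 | dimethyl malonate | COC(=O)CC(=O)OC | starting material
12 | (5S)-5-[(2E,6E)-farnesyl]-5-methyloct-3-yne-2,6-dione | CC(C)=CCC/C(C)=C/CC/C(C)=C/C[C@](C#CC(C)=O)(C)C(=O)CC | intermediate
13 | dimethyl 2-[(3E,5S)-5-[(2E,6E)-farnesyl]-5-methyl-2,6-dioxooct-3-en-4-yl]malonate | CC(C)=CCC/C(C)=C/CC/C(C)=C/C[C@](/C(=C/C(C)=O)C(C(=O)OC)C(=O)OC)(C)C(=O)CC | intermediate
14 | methyl 4-[(1S)-1-[(2E,6E)-farnesyl]-1-methyl-2-oxobutyl]-6-methyl-2-oxo-2H-pyran-3-carboxylate | CC(C)=CCC/C(C)=C/CC/C(C)=C/C[C@](c1cc(C)oc(=O)c1C(=O)OC)(C)C(=O)CC | intermediate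
15 | (5S)-5-[(2E,6E)-farnesyl]-8-hydroxy-3,5,7-trimethyl-1H-isochromene-1,6(5H)-dione | CC(C)=CCC/C(C)=C/CC/C(C)=C/C[C@]1(C)C(=O)C(C)=C(O)c2c1cc(C)oc2=O | target

Total step count: 9. Longest linear sequence: 9 steps (1 to 15; compounds 2, 10 and 11 enter as purchased).

Steps most likely to fail

**Step 8.**
- What may go wrong: amine-induced dehydrochlorination of acetyl chloride to ketene may outrun the coupling. Conjugate addition beside the quaternary carbon may also be so slow that the ynone is lost to oligomerisation.
- Fallback, setting out from 8 and coming back at 14: the three bonds are made in separate operations that can each be optimised.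
- Deprotonation of 8 with LiN(i-Pr)2 (THF, −78 °C) and addition of the acetylide to acetaldehyde should give the propargylic alcohol (2S,4E,8E)-2-(3-hydroxybut-1-yn-1-yl)-N-methoxy-N,2,5,9,13-pentamethyltetradeca-4,8,12-trienamide F1, as an inconsequential mixture of carbinol epimers.
- Excess EtMgBr should turn its Weinreb amide into the hydroxy ketone (4S)-4-[(2E,6E)-farnesyl]-7-hydroxy-4-methyloct-5-yn-3-one F2.
- MnO2 in CH2Cl2 should oxidise the propargylic alcohol to 12, now isolated and purified.
- Preformed sodium dimethyl malonate (11, NaH, THF, reflux) should then deliver 14 by way of 13.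

**Step 2.**
- What may go wrong: there may be insufficient discrimination between the two enantiotopic esters, the opposite sense of hydrolysis, or sluggish turnover of a very lipophilic substrate in water.
- Fallback, setting out from 3 and coming back at 4: enzymatic desymmetrisation is replaced by classical resolution.
- One equivalent of KOH in MeOH should give the racemic half-ester 2-(methoxycarbonyl)-2,5,9,13-tetramethyltetradeca-4,8,12-trienoic acid F3.
- Fractional crystallisation with one enantiomer of 1-phenylethylamine should give the 1-phenylethylammonium salt of the R half-ester F4. The amine enantiomer that gives the less soluble diastereomeric salt with this half-ester is chosen by trial.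
- Acidification returns 4.
- The same crystallisation can raise the enantiomeric purity of enzymatically made material.

**Step 6.**
- What may go wrong: methoxide-induced deformylation (retro-Claisen cleavage) of the non-enolisable α-formyl amide may occur before olefination takes place.
- Fallback, setting out from 7 and coming back at 9: a base-free olefination replaces the diazophosphonate chemistry.
- CBr4 and PPh3 (CH2Cl2, 0 °C) should give the dibromoalkene (2S,4E,8E)-2-(2,2-dibromoethenyl)-N-methoxy-N,2,5,9,13-pentamethyltetradeca-4,8,12-trienamide F5.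
- Excess EtLi (THF, −78 to 0 °C) should then do two jobs. It effects the Corey–Fuchs bromine–lithium exchange and rearrangement to the acetylide, and it adds to the Weinreb amide.
- Aqueous work-up then gives 9 directly and 8 is bypassed.

Further compounds
F1 | step 8 | (2S,4E,8E)-2-(3-hydroxybut-1-yn-1-yl)-N-methoxy-N,2,5,9,13-pentamethyltetradeca-4,8,12-trienamide (carbinol epimers) | CC(C)=CCC/C(C)=C/CC/C(C)=C/C[C@](C#CC(C)O)(C)C(=O)N(C)OC
F2 | step 8 | (4S)-4-[(2E,6E)-farnesyl]-7-hydroxy-4-methyloct-5-yn-3-one (carbinol epimers) | CC(C)=CCC/C(C)=C/CC/C(C)=C/C[C@](C#CC(C)O)(C)C(=O)CC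
F3 | step 2 | racemic (4E,8E)-2-(methoxycarbonyl)-2,5,9,13-tetramethyltetradeca-4,8,12-trienoic acid | CC(C)=CCC/C(C)=C/CC/C(C)=C/CC(C)(C(=O)OC)C(=O)O
F4 | step 2 | 1-phenylethylammonium salt of the R half-ester (hand of the amine not drawn) | CC(C)=CCC/C(C)=C/CC/C(C)=C/C[C@](C(=O)OC)(C)C(=O)[O-].CC([NH3+])c1ccccc1
F5 | step 6 | (2S,4E,8E)-2-(2,2-dibromoethenyl)-N-methoxy-N,2,5,9,13-pentamethyltetradeca-4,8,12-trienamide | CC(C)=CCC/C(C)=C/CC/C(C)=C/C[C@](C=C(Br)Br)(C)C(=O)N(C)OC
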